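**Retrosynthetic overview**
- Feature (chain numbered from the alkyne CH, C1, to the ethyl CH3, C15): the oxepene oxygen bridges C7 and C12 and sits between bromine on C13 (anti to the O–C12 bond) and the acetate on C6. This array is what a bromonium ion, an epoxide oxygen and an acetate leave behind.
- The last disconnection is the alkyne C–Si bond. Before it, O–C12, C13–Br and C6–OAc are cut in one operation, back to a cis-(6R,7S)-epoxy-(3Z,9Z,12E)-trienyne, N-bromosuccinimide and acetic acid. The oxepene is the only ring and closes in this step.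
- The epoxy trienyne comes from semihydrogenation of a C9≡C10 alkyne, and the C8–C9 bond from a 2,3-epoxy triflate and the lithium acetylide of (E)-hept-4-en-1-yne.
- The epoxy alcohol comes from Sharpless epoxidation of a (2Z,5Z)-dienynol, assembled from (Z)-1,3-dichloropropene, propargyl alcohol and trimethylsilylacetylene.

Key step: step 9

Assumption: the ring alkene C9=C10, which carries no descriptor in the target, is Z, as a seven-membered ring requires.

**Step 1**
Reactants: 1 (Z)-1,3-dichloropropene; 2 propargyl alcohol (prop-2-yn-1-ol)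
Product: 3 (5Z)-6-chlorohex-5-en-2-yn-1-ol
Conditions: CuI (10 mol %), n-Bu4NI (10 mol %), K2CO3, DMF, rt
Reagents that add atoms: none
Why: Copper-mediated coupling of a terminal alkyne with an allylic halide: the copper acetylide should displace only the allylic chloride at its CH2 terminus, while the vinylic chloride is inert, so the Z chloroalkene is carried through unchanged.

**Step 2**
Reactants: 3 (5Z)-6-chlorohex-5-en-2-yn-1-ol
Product: 4 (2Z,5Z)-6-chlorohexa-2,5-dien-1-ol
Conditions: H2 (1 atm), Pd/CaCO3 poisoned with Pb(OAc)2 (Lindlar catalyst), quinoline, EtOAc, rt, stopped after 1 equiv H2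
Reagents that add atoms: none
Why: Lindlar semihydrogenation adds H2 syn to the alkyne on the poisoned palladium surface and should give the 2Z allylic alcohol, the vinylic C–Cl bond being resistant to hydrogenolysis under these conditions.

**Step 3**
Reactants: 4 (2Z,5Z)-6-chlorohexa-2,5-dien-1-ol; 5 trimethylsilylacetylene
Product: 6 (2Z,5Z)-8-(trimethylsilyl)octa-2,5-dien-7-yn-1-ol
Conditions: PdCl2(PhCN)2 (5 mol %), CuI (10 mol %), piperidine, rt
Reagents that add atoms: none
Why: Sonogashira coupling of a (Z)-1-chloroalkene: the weakly ligated palladium precatalyst, reduced in piperidine to zerovalent palladium, should add oxidatively to the vinylic chloride at room temperature and couple with retention, giving the Z enyne.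

**Step 4**
Reactants: 6 (2Z,5Z)-8-(trimethylsilyl)octa-2,5-dien-7-yn-1-ol
Product: 7 [(2S,3R)-3-[(2Z)-5-(trimethylsilyl)pent-2-en-4-yn-1-yl]oxiran-2-yl]methanol
Conditions: Ti(OiPr)4 (0.3 equiv), L-(+)-diethyl tartrate (0.36 equiv), t-BuOOH (anhydrous, in decane), 4 Å MS, CH2Cl2, −20 °C
Reagents that add atoms: tert-butyl hydroperoxide, CC(C)(C)OO
Why: Sharpless asymmetric epoxidation: the titanium tartrate catalyst binds the allylic hydroxyl and delivers oxygen only to the allylic alkene, and L-(+)-tartrate selects the face that gives the 2S carbinol-side carbon, so the Z alkene should give the cis-(2S,3R) epoxide (6R,7S in chain numbering), both stereocentres being set by the reagent.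

**Step 5**
Reactants: 7 [(2S,3R)-3-[(2Z)-5-(trimethylsilyl)pent-2-en-4-yn-1-yl]oxiran-2-yl]methanol
Product: 8 [(2S,3R)-3-[(2Z)-5-(trimethylsilyl)pent-2-en-4-yn-1-yl]oxiran-2-yl]methyl trifluoromethanesulfonate
Conditions: Tf2O, 2,6-lutidine, CH2Cl2, −78 °C; used at once without chromatography
Reagents that add atoms: trifluoromethanesulfonic anhydride, O=S(=O)(OS(=O)(=O)C(F)(F)F)C(F)(F)F
Why: O-sulfonylation of the primary alcohol with a hindered base at low temperature should give the epoxy triflate without touching the epoxide or either stereocentre.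

**Step 6**
Reactants: 9 (E)-1-bromopent-2-ene; 10 ethynylmagnesium bromide
Product: 11 (4E)-hept-4-en-1-yne
Conditions: CuBr·SMe2 (5 mol %), THF, 0 °C to rt; careful distillation
Reagents that add atoms: none
Why: Copper-catalysed coupling of an alkynyl Grignard reagent with a primary allylic bromide should substitute at the CH2 terminus and leave the E alkene of 9 untouched; no stereocentre is formed.

**Step 7**
Reactants: 11 (4E)-hept-4-en-1-yne; 8 [(2S,3R)-3-[(2Z)-5-(trimethylsilyl)pent-2-en-4-yn-1-yl]oxiran-2-yl]methyl trifluoromethanesulfonate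
Product: 13 (2R,3S)-2-[(2Z)-5-(trimethylsilyl)pent-2-en-4-yn-1-yl]-3-[(5E)-oct-5-en-2-yn-1-yl]oxirane, via lithium acetylide 12 (not isolated)
Conditions: 11, n-BuLi, THF, −78 °C; then 8, THF/DMPU, −78 to −40 °C
Reagents that add atoms: none
Why: Alkynylation of a 2,3-epoxy triflate: SN2 displacement of the primary triflate by the lithium acetylide at −78 °C is far faster than opening of the unactivated epoxide, so the C8–C9 bond should form with both epoxide stereocentres intact.

**Step 8**
Reactants: 13 (2R,3S)-2-[(2Z)-5-(trimethylsilyl)pent-2-en-4-yn-1-yl]-3-[(5E)-oct-5-en-2-yn-1-yl]oxirane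
Product: 14 (2R,3S)-2-[(2Z)-5-(trimethylsilyl)pent-2-en-4-yn-1-yl]-3-[(2Z,5E)-octa-2,5-dien-1-yl]oxirane
Conditions: H2 (1 atm), Pd/CaCO3 poisoned with Pb(OAc)2 (Lindlar catalyst), quinoline, hexane/EtOAc, 0 °C, stopped after 1 equiv H2
Reagents that add atoms: none
Why: Lindlar semihydrogenation: the unhindered dialkyl alkyne C9≡C10 should be adsorbed and reduced well before the silyl-capped conjugated alkyne, and syn addition of H2 gives the 9Z alkene.

**Step 9**
Reactants: 14 (2R,3S)-2-[(2Z)-5-(trimethylsilyl)pent-2-en-4-yn-1-yl]-3-[(2Z,5E)-octa-2,5-dien-1-yl]oxirane; 15 N-bromosuccinimide; 16 acetic acid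
Product: 19 (1S,3Z)-1-[(2S,7R)-7-[(1S)-1-bromopropyl]-2,3,6,7-tetrahydrooxepin-2-yl]-6-(trimethylsilyl)hex-3-en-5-yn-1-yl acetate, via bromonium ion 17 (not isolated), via epoxonium ion 18 (not isolated)
Conditions: NBS (1.1 equiv), AcOH (10 equiv), (CF3)2CHOH, 4 Å MS, 0 °C, dark, 0.01 M
Reagents that add atoms: none
Why: N-Bromosuccinimide activated by the fluorinated alcohol transfers Br+ reversibly to the isolated alkenes, and only the bromonium ion on C12=C13 (17) has a productive exit: the epoxide oxygen opens it at C12 anti to bromine, closing the oxepene, and the resulting 1-oxoniabicyclo[5.1.0]oct-4-ene 18 is opened by acetic acid at C6 with inversion. The closest known reaction type is the bromonium-initiated epoxide-opening cascade in a fluorinated alcohol that ends with capture of the epoxonium ion by an added carboxylic acid. The single ring closes in 7-exo mode (C13 stays outside the ring); the alternatives are 8-endo attack at C13 and, for a bromonium ion on C9=C10, a four-membered closure at C9 or a strained 5-endo opening at C10. C13 (S) and C12 (R) follow from anti addition across the E alkene, the alkene face being chosen by C7 through a chair-like transition state with the C7 and C12 substituents pseudo-equatorial (7,12-cis); C6 becomes S by inversion of the 6R epoxide carbon, and C7 keeps its configuration. The step needs site selectivity for C12=C13 (the enyne alkene is deactivated by conjugation and a C9=C10 bromonium ion should revert), exo opening of 18 at C6 rather than ring expansion at C7 to an oxocene, and no direct addition of acetic acid to 17. The Z alkene C9=C10 holds the epoxide oxygen near C12, and high dilution with only a moderate excess of acetic acid should favour the intramolecular relay.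

**Step 10**
Reactants: 19 (1S,3Z)-1-[(2S,7R)-7-[(1S)-1-bromopropyl]-2,3,6,7-tetrahydrooxepin-2-yl]-6-(trimethylsilyl)hex-3-en-5-yn-1-yl acetate
Product: 20 (1S,3Z)-1-[(2S,7R)-7-[(1S)-1-bromopropyl]-2,3,6,7-tetrahydrooxepin-2-yl]hex-3-en-5-yn-1-yl acetate
Conditions: n-Bu4NF (1.2 equiv), AcOH (1.5 equiv), THF, 0 °C
Reagents that add atoms: none
Why: Fluoride-induced protodesilylation of the alkynylsilane: attack of fluoride at silicon releases the acetylide, which acetic acid protonates at once, and the buffering should prevent elimination of HBr and loss of the acetate.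

**Compound list**
1 | (Z)-1,3-dichloropropene | Cl/C=C\CCl | starting material
2 | propargyl alcohol (prop-2-yn-1-ol) | C#CCO | starting material
3 | (5Z)-6-chlorohex-5-en-2-yn-1-ol | OCC#CC/C=C\Cl | intermediate
4 | (2Z,5Z)-6-chlorohexa-2,5-dien-1-ol | OC/C=C\C/C=C\Cl | intermediate
5 | trimethylsilylacetylene | C#C[Si](C)(C)C | starting material
6 | (2Z,5Z)-8-(trimethylsilyl)octa-2,5-dien-7-yn-1-ol | OC/C=C\C/C=C\C#C[Si](C)(C)C | intermediate
7 | [(2S,3R)-3-[(2Z)-5-(trimethylsilyl)pent-2-en-4-yn-1-yl]oxiran-2-yl]methanol | C[Si](C)(C)C#C/C=C\C[C@H]1O[C@H]1CO | intermediate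
8 | [(2S,3R)-3-[(2Z)-5-(trimethylsilyl)pent-2-en-4-yn-1-yl]oxiran-2-yl]methyl trifluoromethanesulfonate | C[Si](C)(C)C#C/C=C\C[C@H]1O[C@H]1COS(=O)(=O)C(F)(F)F | intermediate
9 | (E)-1-bromopent-2-ene | CC/C=C/CBr | starting material
10 | ethynylmagnesium bromide | C#C[Mg]Br | starting material
11 | (4E)-hept-4-en-1-yne | C#CC/C=C/CC | intermediate
12 | lithium (4E)-hept-4-en-1-yn-1-ide (lithium acetylide of 11) | [Li]C#CC/C=C/CC | intermediate
13 | (2R,3S)-2-[(2Z)-5-(trimethylsilyl)pent-2-en-4-yn-1-yl]-3-[(5E)-oct-5-en-2-yn-1-yl]oxirane; cis-(6R,7S)-epoxide, chain (3Z,12E)-diene-1,9-diyne | C[Si](C)(C)C#C/C=C\C[C@H]1O[C@H]1CC#CC/C=C/CC | intermediate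
14 | (2R,3S)-2-[(2Z)-5-(trimethylsilyl)pent-2-en-4-yn-1-yl]-3-[(2Z,5E)-octa-2,5-dien-1-yl]oxirane; cis-(6R,7S)-epoxy-(3Z,9Z,12E)-trienyne | C[Si](C)(C)C#C/C=C\C[C@H]1O[C@H]1C/C=C\C/C=C/CC | intermediate
15 | N-bromosuccinimide | O=C1CCC(=O)N1Br | starting material
16 | acetic acid | CC(=O)O | starting material
17 | (12S,13S)-bromonium ion of 14 at C12=C13, epoxide intact | C[Si](C)(C)C#C/C=C\C[C@H]1O[C@H]1C/C=C\C[C@H]1[C@H](CC)[Br+]1 | intermediate
18 | epoxonium ion, 1-oxoniabicyclo[5.1.0]oct-4-ene with O+ bonded to C6, C7 and C12 and bromine on C13 | C[Si](C)(C)C#C/C=C\C[C@@H]1[C@@H]2CC=CC[C@H]([C@@H](Br)CC)[O+]12 | intermediate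
19 | (1S,3Z)-1-[(2S,7R)-7-[(1S)-1-bromopropyl]-2,3,6,7-tetrahydrooxepin-2-yl]-6-(trimethylsilyl)hex-3-en-5-yn-1-yl acetate | C[Si](C)(C)C#C/C=C\C[C@H](OC(C)=O)[C@@H]1CC=CC[C@H]([C@@H](Br)CC)O1 | intermediate
20 | (1S,3Z)-1-[(2S,7R)-7-[(1S)-1-bromopropyl]-2,3,6,7-tetrahydrooxepin-2-yl]hex-3-en-5-yn-1-yl acetate; (3Z,6S,7S,12R,13S) in chain numbering | C#C/C=C\C[C@H](OC(C)=O)[C@@H]1CC=CC[C@H]([C@@H](Br)CC)O1 | target

**Step count**
Total: 10 steps. Longest linear sequence: 9 steps (steps 1–5 and 7–10); step 6 makes the second fragment.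

**Steps most likely to fail**

1. Step 9. Several processes can divert the cascade:
- bromonium capture on the other face of C12=C13, leading to the 7,12-trans oxepene;
- capture of a C9=C10 bromonium ion by the epoxide oxygen in a 5-endo opening, leading to a bromotetrahydrofuran;
- opening of the epoxonium ion at C7, with ring expansion to the oxocene;
- interception of the bromonium ion by acetic acid or solvent before the epoxide reacts.

Fallback: the ring-forming relay is separated from the esterification. It sets out from 14, which is treated with NBS and water (20 equiv) in (CF3)2CHOH at 0 °C, so that water ends the cascade and gives (1S,3Z)-1-[(2S,7R)-7-[(1S)-1-bromopropyl]-2,3,6,7-tetrahydrooxepin-2-yl]-6-(trimethylsilyl)hex-3-en-5-yn-1-ol F1. This polar alcohol can be freed from regio- and stereoisomers by chromatography. Acetylation (Ac2O, pyridine, DMAP, CH2Cl2, 0 °C) brings it back to the route at 19.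

2. Step 8. Hydrogen may be taken up by the silyl-capped enyne as well, and once the C9≡C10 alkyne is consumed the skipped alkenes may be reduced or isomerised.

Fallback: the sequence is reordered so that no silyl alkyne is present during hydrogenation. It sets out from 4.
- Sharpless epoxidation with L-(+)-diethyl tartrate, as in step 4, gives [(2S,3R)-3-[(2Z)-3-chloroprop-2-en-1-yl]oxiran-2-yl]methanol F2.
- Tf2O and 2,6-lutidine give the triflate F3.
- Displacement with lithium acetylide 12, as in step 7, gives (2R,3S)-2-[(2Z)-3-chloroprop-2-en-1-yl]-3-[(5E)-oct-5-en-2-yn-1-yl]oxirane F4.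
- Lindlar semihydrogenation, to which the vinylic chloride is inert, gives (2R,3S)-2-[(2Z)-3-chloroprop-2-en-1-yl]-3-[(2Z,5E)-octa-2,5-dien-1-yl]oxirane F5.
- Sonogashira coupling with 5 (PdCl2(PhCN)2, CuI, piperidine, rt) then installs the silyl enyne last and returns to the route at 14.

3. Step 4. Z allylic alcohols are the slowest and least face-selective class for the titanium tartrate catalyst. Incomplete facial discrimination would carry the enantiomer of 7 through every later step, and slow turnover gives the epoxy alcohol time to open.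

Fallback: enantiomeric enrichment by crystallisation is added to reagent control. It sets out from 7, which is esterified with 4-bromobenzoyl chloride and pyridine to [(2S,3R)-3-[(2Z)-5-(trimethylsilyl)pent-2-en-4-yn-1-yl]oxiran-2-yl]methyl 4-bromobenzoate F6. The ester is recrystallised to enantiomeric purity, and reductive cleavage with i-Bu2AlH in CH2Cl2 at −78 °C, which spares the alkynylsilane and the epoxide, returns to the route at 7.

**Further compounds**
F1 | step 9 | (1S,3Z)-1-[(2S,7R)-7-[(1S)-1-bromopropyl]-2,3,6,7-tetrahydrooxepin-2-yl]-6-(trimethylsilyl)hex-3-en-5-yn-1-ol | C[Si](C)(C)C#C/C=C\C[C@H](O)[C@@H]1CC=CC[C@H]([C@@H](Br)CC)O1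
F2 | step 8 | [(2S,3R)-3-[(2Z)-3-chloroprop-2-en-1-yl]oxiran-2-yl]methanol | Cl/C=C\C[C@H]1O[C@H]1CO
F3 | step 8 | [(2S,3R)-3-[(2Z)-3-chloroprop-2-en-1-yl]oxiran-2-yl]methyl trifluoromethanesulfonate | Cl/C=C\C[C@H]1O[C@H]1COS(=O)(=O)C(F)(F)F
F4 | step 8 | (2R,3S)-2-[(2Z)-3-chloroprop-2-en-1-yl]-3-[(5E)-oct-5-en-2-yn-1-yl]oxirane | Cl/C=C\C[C@H]1O[C@H]1CC#CC/C=C/CC
F5 | step 8 | (2R,3S)-2-[(2Z)-3-chloroprop-2-en-1-yl]-3-[(2Z,5E)-octa-2,5-dien-1-yl]oxirane | Cl/C=C\C[C@H]1O[C@H]1C/C=C\C/C=C/CC
F6 | step 4 | [(2S,3R)-3-[(2Z)-5-(trimethylsilyl)pent-2-en-4-yn-1-yl]oxiran-2-yl]methyl 4-bromobenzoate | C[Si](C)(C)C#C/C=C\C[C@H]1O[C@H]1COC(=O)c1ccc(Br)cc1
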